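**Retrosynthetic overview**
1. Target ⇐ one global acidolysis of a tetra-MOM / PMB ester / tert-butyl ester precursor; the C4–O succinate ⇐ regioselective acylation of the cis-3,4-diol with tert-butyl succinyl chloride (fragment S, from succinic anhydride).
2. C1–O and C5–O cinnamates ⇐ two acylations with one acid chloride (fragment A), whose aryl–vinyl bond comes from a Heck coupling of brominated bis-MOM catechol with acrylic acid.
3. Core ⇐ 3,4-O-isopropylidene quinide ⇐ exo-dihydroxylation of a bicyclic vinyl lactone; the lactone is opened (cesium salt, then PMB ester) only after the C1 ester is in place.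
4. Key step: the vinyl lactone (C5–O bond, absolute configuration at C5 and C1) ⇐ racemic 1-hydroxycyclohex-3-ene-1-carboxylic acid by a copper-catalysed enantioconvergent allylic C–H lactonization through a symmetric allyl radical.
5. Ring order: carbocycle (Diels–Alder of butadiene and acrylic acid), then the gamma-lactone (C–H lactonization), then the temporary dioxolane; lactone and dioxolane are opened again later, and the arene rings come from catechol.

Assumption: the target is read as 1,5-di-O-caffeoyl-4-O-succinylquinic acid of the (−)-quinic series (ring carbons 1S,3R,4R,5R). Positions are numbered as in quinic acid (C1 carries CO2H; O3 and O4 cis; O5 trans to O4 and cis to CO2H), and "quinide/quinate" names imply that configuration.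
The enantiomer of the ligand that gives (1S,5R)-15 is used in step 9. Compounds 11 and 14 are racemates (SMILES without stereo).

**Fragment A**

Step 1
Reactants: 1 catechol
Product: 2 1,2-bis(methoxymethoxy)benzene
Conditions: MOMCl (2.5 equiv), i-Pr2NEt (3 equiv), CH2Cl2, 0 °C to rt
Reagents that add atoms: chloromethyl methyl ether (MOMCl), COCCl
Why: Base-mediated O-alkylation of both phenols (acetal protection); the MOM ethers tolerate every later basic, oxidative and acylating step and leave in the final acid step.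

Step 2
Reactants: 2 1,2-bis(methoxymethoxy)benzene
Product: 3 4-bromo-1,2-bis(methoxymethoxy)benzene
Conditions: NBS (1.05 equiv), MeCN, 0 °C to rt, dark
Reagents that add atoms: N-bromosuccinimide, O=C1CCC(=O)N1Br
Why: Electrophilic aromatic bromination: NBS in MeCN brominates the doubly alkoxy-activated ring para to one oxygen (C4), the least hindered activated position.

Step 3
Reactants: 3 4-bromo-1,2-bis(methoxymethoxy)benzene; 4 acrylic acid
Product: 5 (E)-3-[3,4-bis(methoxymethoxy)phenyl]prop-2-enoic acid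
Conditions: Pd(OAc)2 (2 mol %), P(o-tol)3 (6 mol %), Et3N (3 equiv), DMF, 100 °C; citric acid work-up (pH 4)
Reagents that add atoms: none
Why: Mizoroki–Heck reaction: the aryl–palladium species adds across acrylic acid and syn beta-hydride elimination delivers the E-cinnamic acid.

Step 4
Reactants: 5 (E)-3-[3,4-bis(methoxymethoxy)phenyl]prop-2-enoic acid
Product: 6 (E)-3-[3,4-bis(methoxymethoxy)phenyl]prop-2-enoyl chloride
Conditions: 1-chloro-N,N,2-trimethylprop-1-en-1-amine (1.2 equiv), CH2Cl2, 0 °C to rt; concentrated, used crude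
Reagents that add atoms: 1-chloro-N,N,2-trimethylprop-1-en-1-amine (Ghosez reagent), CC(C)=C(Cl)N(C)C
Why: Neutral acid-chloride formation with an alpha-chloroenamine (Ghosez), which releases no HCl and so spares the MOM acetals.

**Fragment S**

Step 5
Reactants: 7 succinic anhydride
Product: 8 4-tert-butoxy-4-oxobutanoic acid
Conditions: t-BuOH (3 equiv), N-hydroxysuccinimide (0.3 equiv), DMAP (0.1 equiv), Et3N (0.3 equiv), toluene, reflux
Reagents that add atoms: tert-butanol, CC(C)(C)O
Why: Nucleophile-catalysed alcoholysis of the cyclic anhydride opens it once and stops at the mono tert-butyl ester.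

Step 6
Reactants: 8 4-tert-butoxy-4-oxobutanoic acid
Product: 9 tert-butyl 4-chloro-4-oxobutanoate
Conditions: (COCl)2 (1.2 equiv), DMF (cat.), CH2Cl2, 0 °C, 1 h; concentrated, used at once
Reagents that add atoms: oxalyl chloride, O=C(Cl)C(=O)Cl
Why: Vilsmeier-type conversion of the free acid into its chloride at 0 °C; the tert-butyl ester survives the short exposure.

**Core**

Step 7
Reactants: 10 buta-1,3-diene; 4 acrylic acid
Product: 11 rac-cyclohex-3-ene-1-carboxylic acid
Conditions: hydroquinone (1 mol %), toluene, sealed vessel, 120 °C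
Reagents that add atoms: none
Why: Thermal Diels–Alder cycloaddition builds the cyclohexene; the single stereocentre forms racemic and is erased in step 8.

Step 8
Reactants: 11 rac-cyclohex-3-ene-1-carboxylic acid
Product: 14 rac-1-hydroxycyclohex-3-ene-1-carboxylic acid, via dilithium enediolate 12 (not isolated), via dilithium peroxy carboxylate 13 (not isolated)
Conditions: LDA (2.2 equiv), THF, 0 to 40 °C; O2, −78 °C to rt; aq Na2SO3; HCl to pH 2
Reagents that add atoms: dioxygen, O=O
Why: alpha-Hydroxylation of the carboxylic acid dianion with O2 (enolate oxygenation) and sulfite reduction of the hydroperoxide; C1 forms racemic and is resolved by convergence in step 9.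

Step 9
Reactants: 14 rac-1-hydroxycyclohex-3-ene-1-carboxylic acid
Product: 15 (1S,5R)-1-hydroxy-6-oxabicyclo[3.2.1]oct-3-en-7-one
Conditions: Cu(MeCN)4PF6 (10 mol %), 2,2'-(propane-2,2-diyl)bis(4-tert-butyl-4,5-dihydro-1,3-oxazole) (12 mol %, enantiomer chosen for the C5 configuration of 15), NFSI (1.3 equiv), Li2CO3 (1.0 equiv), PhCl, 0 °C to rt; dilute HCl work-up
Reagents that add atoms: none
Why: Proposed new method: a copper-catalysed enantioconvergent allylic C–H lactonization, in which the monovalent copper–bis(oxazoline) complex reduces NFSI to a sulfonimidyl radical that abstracts hydrogen from the allylic CH2 remote from the quaternary carbon (C3 in one enantiomer of 14, C5 in the other; the CH2 next to C1 is shielded and inductively deactivated), so both enantiomers give the same mirror-symmetric C3–C4–C5 allyl radical; divalent copper carrying the substrate's own carboxylate captures it on the carboxyl face, and ligand-controlled C–O reductive elimination from trivalent copper onto one of the two enantiotopic allyl termini closes the gamma-lactone, setting C5 as R and thereby C1 as S; the closest known reactions are the copper/bis(oxazoline) Kharasch–Sosnovsky allylic oxidation of cyclohexene, copper/NFSI radical-relay allylic C–H cyanation and copper-catalysed enantioselective radical lactonization of alkenoic acids.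

Step 10
Reactants: 15 (1S,5R)-1-hydroxy-6-oxabicyclo[3.2.1]oct-3-en-7-one
Product: 16 (1S,3R,4R,5R)-1,3,4-trihydroxy-6-oxabicyclo[3.2.1]octan-7-one (1,5-quinide)
Conditions: K2OsO4·2H2O (2 mol %), NMO (1.5 equiv), acetone/H2O (4:1), rt
Reagents that add atoms: N-methylmorpholine N-oxide, C[N+]1([O-])CCOCC1; water, O
Why: Upjohn syn-dihydroxylation: osmium tetroxide adds to the alkene face opposite the two-atom lactone bridge, so both new hydroxyls (3R,4R) are cis to the C1 hydroxyl and trans to O5, as established for the racemic lactone.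

Step 11
Reactants: 16 1,5-quinide
Product: 17 3,4-O-isopropylidene-1,5-quinide
Conditions: 2,2-dimethoxypropane (3 equiv), TsOH·H2O (5 mol %), acetone, rt
Reagents that add atoms: 2,2-dimethoxypropane, COC(C)(C)OC
Why: Acid-catalysed transketalization: only the cis-3,4-diol can form the five-membered acetonide, so the tertiary C1 hydroxyl stays free.

Step 12
Reactants: 17 3,4-O-isopropylidene-1,5-quinide; 6 (E)-3-[3,4-bis(methoxymethoxy)phenyl]prop-2-enoyl chloride
Product: 18 1-O-[(E)-3,4-bis(methoxymethoxy)cinnamoyl]-3,4-O-isopropylidene-1,5-quinide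
Conditions: 6 (1.5 equiv), DMAP (0.5 equiv), pyridine/CH2Cl2, rt to 40 °C
Reagents that add atoms: none
Why: DMAP-catalysed acylation of the tertiary alcohol, which is exposed in the lactone form (known for quinide acetonide and cinnamoyl chlorides).

Step 13
Reactants: 18 1-O-[(E)-3,4-bis(methoxymethoxy)cinnamoyl]-3,4-O-isopropylidene-1,5-quinide
Product: 20 4-methoxybenzyl 1-O-[(E)-3,4-bis(methoxymethoxy)cinnamoyl]-3,4-O-isopropylidenequinate, via cesium carboxylate 19 (not isolated)
Conditions: CsOH·H2O (1.05 equiv), THF/H2O, 0 °C; evaporate (toluene azeotrope); PMBCl (1.2 equiv), DMF, rt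
Reagents that add atoms: cesium hydroxide monohydrate, [Cs+].[OH-].O; 4-methoxybenzyl chloride, COc1ccc(CCl)cc1
Why: Chemoselective saponification (acyl–oxygen cleavage, so C5 keeps its configuration) of the strained alpha-acyloxy gamma-lactone, which is far more electrophilic than the hindered conjugated tertiary ester, followed by SN2 O-alkylation of the cesium carboxylate.

Step 14
Reactants: 20 4-methoxybenzyl 1-O-[(E)-3,4-bis(methoxymethoxy)cinnamoyl]-3,4-O-isopropylidenequinate; 6 (E)-3-[3,4-bis(methoxymethoxy)phenyl]prop-2-enoyl chloride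
Product: 21 4-methoxybenzyl 1,5-bis-O-[(E)-3,4-bis(methoxymethoxy)cinnamoyl]-3,4-O-isopropylidenequinate
Conditions: 6 (1.3 equiv), pyridine (3 equiv), DMAP (0.1 equiv), CH2Cl2, 0 °C to rt
Reagents that add atoms: none
Why: Pyridine/DMAP esterification of the only free hydroxyl, the equatorial secondary 5-OH, with retention because no bond to C5 is broken.

Step 15
Reactants: 21 4-methoxybenzyl 1,5-bis-O-[(E)-3,4-bis(methoxymethoxy)cinnamoyl]-3,4-O-isopropylidenequinate
Product: 22 4-methoxybenzyl 1,5-bis-O-[(E)-3,4-bis(methoxymethoxy)cinnamoyl]quinate (3,4-diol)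
Conditions: AcOH/H2O (4:1), 45 °C, monitored
Reagents that add atoms: none
Why: Acid-catalysed ketal hydrolysis, which is much faster than cleavage of aryl MOM acetals or of the PMB ester in aqueous acetic acid, and acid does not promote acyl migration.

Step 16
Reactants: 22 4-methoxybenzyl 1,5-bis-O-[(E)-3,4-bis(methoxymethoxy)cinnamoyl]quinate; 9 tert-butyl 4-chloro-4-oxobutanoate
Product: 23 4-methoxybenzyl 4-O-(4-tert-butoxy-4-oxobutanoyl)-1,5-bis-O-[(E)-3,4-bis(methoxymethoxy)cinnamoyl]quinate
Conditions: 9 (1.3 equiv), Ph2BOCH2CH2NH2 (10 mol %), i-Pr2NEt (1.5 equiv), MeCN, 0 °C to rt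
Reagents that add atoms: none
Why: Borinic-acid-catalysed regioselective acylation of a cis-1,2-diol: the tetracoordinate borinate of the 3,4-diol reacts at its equatorial oxygen (O4) and leaves the axial 3-OH free.

Step 17
Reactants: 23 4-methoxybenzyl 4-O-(4-tert-butoxy-4-oxobutanoyl)-1,5-bis-O-[(E)-3,4-bis(methoxymethoxy)cinnamoyl]quinate
Product: 24 1,5-di-O-caffeoyl-4-O-succinylquinic acid (target, CNP0291856.1)
Conditions: TFA/CH2Cl2 (1:1), H2O (5 vol %), anisole (10 equiv), 0 °C to rt
Reagents that add atoms: none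
Why: Global acidolysis: SN1 cleavage of the tert-butyl and PMB esters and hydrolysis of the four MOM acetals, with the acidic medium suppressing acyl migration and no stereocentre touched.

**Compound list**
1 | catechol | Oc1ccccc1O | starting material
2 | 1,2-bis(methoxymethoxy)benzene | COCOc1ccccc1OCOC | intermediate
3 | 4-bromo-1,2-bis(methoxymethoxy)benzene | COCOc1ccc(Br)cc1OCOC | intermediate
4 | acrylic acid | C=CC(=O)O | starting material
5 | (E)-3-[3,4-bis(methoxymethoxy)phenyl]prop-2-enoic acid | COCOc1ccc(/C=C/C(=O)O)cc1OCOC | intermediate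
6 | (E)-3-[3,4-bis(methoxymethoxy)phenyl]prop-2-enoyl chloride | COCOc1ccc(/C=C/C(=O)Cl)cc1OCOC | intermediate
7 | succinic anhydride | O=C1CCC(=O)O1 | starting material
8 | 4-tert-butoxy-4-oxobutanoic acid | CC(C)(C)OC(=O)CCC(=O)O | intermediate
9 | tert-butyl 4-chloro-4-oxobutanoate | CC(C)(C)OC(=O)CCC(=O)Cl | intermediate
10 | buta-1,3-diene | C=CC=C | starting material
11 | rac-cyclohex-3-ene-1-carboxylic acid | OC(=O)C1CCC=CC1 | intermediate
12 | dilithium enediolate of 11 (not isolated) | [Li+].[Li+].[O-]C([O-])=C1CCC=CC1 | intermediate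
13 | dilithium salt of rac-1-hydroperoxycyclohex-3-ene-1-carboxylic acid (not isolated) | [Li+].[Li+].[O-]OC1(CCC=CC1)C([O-])=O | intermediate
14 | rac-1-hydroxycyclohex-3-ene-1-carboxylic acid | OC(=O)C1(O)CCC=CC1 | intermediate
15 | (1S,5R)-1-hydroxy-6-oxabicyclo[3.2.1]oct-3-en-7-one | C1=CC[C@]2(O)C[C@H]1OC2=O | intermediate
16 | (1S,3R,4R,5R)-1,3,4-trihydroxy-6-oxabicyclo[3.2.1]octan-7-one (1,5-quinide) | O[C@@H]1[C@H](O)C[C@]2(O)C[C@H]1OC2=O | intermediate
17 | 3,4-O-isopropylidene-1,5-quinide | CC1(C)O[C@@H]2[C@H](O1)C[C@]3(O)C[C@H]2OC3=O | intermediate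
18 | 1-O-[(E)-3,4-bis(methoxymethoxy)cinnamoyl]-3,4-O-isopropylidene-1,5-quinide | CC1(C)O[C@@H]2[C@H](O1)C[C@]3(OC(=O)/C=C/c4ccc(OCOC)c(OCOC)c4)C[C@H]2OC3=O | intermediate
19 | cesium 1-O-[(E)-3,4-bis(methoxymethoxy)cinnamoyl]-3,4-O-isopropylidenequinate (not isolated) | CC1(C)O[C@@H]2[C@H](O1)C[C@@](OC(=O)/C=C/c3ccc(OCOC)c(OCOC)c3)(C(=O)[O-])C[C@H]2O.[Cs+] | intermediate
20 | 4-methoxybenzyl 1-O-[(E)-3,4-bis(methoxymethoxy)cinnamoyl]-3,4-O-isopropylidenequinate (5-OH free) | CC1(C)O[C@@H]2[C@H](O1)C[C@@](OC(=O)/C=C/c3ccc(OCOC)c(OCOC)c3)(C(=O)OCc3ccc(OC)cc3)C[C@H]2O | intermediate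
21 | 4-methoxybenzyl 1,5-bis-O-[(E)-3,4-bis(methoxymethoxy)cinnamoyl]-3,4-O-isopropylidenequinate | CC1(C)O[C@@H]2[C@H](O1)C[C@@](OC(=O)/C=C/c3ccc(OCOC)c(OCOC)c3)(C(=O)OCc3ccc(OC)cc3)C[C@H]2OC(=O)/C=C/c1ccc(OCOC)c(OCOC)c1 | intermediate
22 | 4-methoxybenzyl 1,5-bis-O-[(E)-3,4-bis(methoxymethoxy)cinnamoyl]quinate (3,4-diol) | O[C@@H]1[C@H](O)C[C@@](OC(=O)/C=C/c2ccc(OCOC)c(OCOC)c2)(C(=O)OCc2ccc(OC)cc2)C[C@H]1OC(=O)/C=C/c1ccc(OCOC)c(OCOC)c1 | intermediate
23 | 4-methoxybenzyl 4-O-(4-tert-butoxy-4-oxobutanoyl)-1,5-bis-O-[(E)-3,4-bis(methoxymethoxy)cinnamoyl]quinate | CC(C)(C)OC(=O)CCC(=O)O[C@@H]1[C@H](O)C[C@@](OC(=O)/C=C/c2ccc(OCOC)c(OCOC)c2)(C(=O)OCc2ccc(OC)cc2)C[C@H]1OC(=O)/C=C/c1ccc(OCOC)c(OCOC)c1 | intermediate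
24 | 1,5-di-O-caffeoyl-4-O-succinylquinic acid, ring carbons (1S,3R,4R,5R) | O=C(O)CCC(=O)O[C@@H]1[C@H](O)C[C@@](OC(=O)/C=C/c2ccc(O)c(O)c2)(C(=O)O)C[C@H]1OC(=O)/C=C/c1ccc(O)c(O)c1 | target

**Step count**
Total steps: 17. Longest linear sequence: 11 (steps 7 to 17). The caffeoyl branch runs 4 + 6 = 10 steps and the succinyl branch 2 + 2 = 4 steps.

**Three steps most likely to fail**

Step 9 (the new reaction). Possible failures are hydrogen abstraction at the CH2 next to C1, capture of the radical by a copper centre carrying another molecule's carboxylate or the sulfonimide (intermolecular ester or C–N product), and oxidation to the allyl cation with uncatalysed, racemic ring closure. A moderate ee can be raised by recrystallizing 17. Fallback, known chemistry only, setting out from 14 and coming back at 15: racemic 14 is resolved by crystallizing its salt with 1-phenylethylamine, used as whichever enantiomer deposits the salt of the (S)-acid, giving 1-phenylethylammonium (S)-1-hydroxycyclohex-3-ene-1-carboxylate F1. Aqueous HCl frees (S)-1-hydroxycyclohex-3-ene-1-carboxylic acid F2. Iodolactonization (I2, KI, NaHCO3, H2O/CH2Cl2, 0 °C) gives, by anti addition, (1S,4R,5R)-1-hydroxy-4-iodo-6-oxabicyclo[3.2.1]octan-7-one F3. DBU (THF, reflux) eliminates HI away from the bridgehead to give 15.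

Step 13. Hydroxide may also cleave the C1 cinnamate. Fallback, setting out from 17 and coming back at 21: the lactone is opened before any ester is present. CsOH·H2O (THF/H2O) gives cesium 3,4-O-isopropylidenequinate F4, and PMBCl in DMF converts it into 4-methoxybenzyl 3,4-O-isopropylidenequinate F5. Both hydroxyls of F5 are then acylated in one operation with excess 6 (3 equiv, DMAP 1.5 equiv, pyridine, 60 °C); the secondary 5-OH reacts at once and the tertiary 1-OH under forcing, giving 21.

Step 16. The O3/O4 selectivity may be poor on this crowded diol. Fallback, setting out from 22 and coming back at 23, with regiocontrol by a different principle (stereoelectronic ortho ester opening and a temporary acyl group): 22 and 2-chloro-1,1,1-trimethoxyethane (CSA cat., CH2Cl2) give the cyclic chloro ortho ester F6 (epimers at the ortho ester carbon). Brief aqueous acetic acid opens it to the axial ester, the 3-O-chloroacetate F7 with 4-OH free. Acylation with 9 (pyridine, DMAP, CH2Cl2, 0 °C) gives the 3-O-chloroacetyl-4-O-succinyl compound F8. Thiourea (2,6-lutidine, MeOH/CH2Cl2, 40 °C) removes the chloroacetyl group selectively and gives 23.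

**Further compounds**
F1 | step 9 | 1-phenylethylammonium (S)-1-hydroxycyclohex-3-ene-1-carboxylate (the amine, one enantiomer, is drawn without stereo) | C1=CCC[C@@](O)(C(=O)[O-])C1.CC([NH3+])c1ccccc1
F2 | step 9 | (S)-1-hydroxycyclohex-3-ene-1-carboxylic acid | C1=CCC[C@@](O)(C(=O)O)C1
F3 | step 9 | (1S,4R,5R)-1-hydroxy-4-iodo-6-oxabicyclo[3.2.1]octan-7-one | I[C@@H]1CC[C@]2(O)C[C@H]1OC2=O
F4 | step 13 | cesium 3,4-O-isopropylidenequinate | CC1(C)O[C@@H]2[C@H](O1)C[C@@](O)(C(=O)[O-])C[C@H]2O.[Cs+]
F5 | step 13 | 4-methoxybenzyl 3,4-O-isopropylidenequinate | CC1(C)O[C@@H]2[C@H](O1)C[C@@](O)(C(=O)OCc3ccc(OC)cc3)C[C@H]2O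
F6 | step 16 | 4-methoxybenzyl 3,4-O-(2-chloro-1-methoxyethylidene)-1,5-bis-O-[(E)-3,4-bis(methoxymethoxy)cinnamoyl]quinate | COC1(CCl)O[C@@H]2[C@H](O1)C[C@@](OC(=O)/C=C/c3ccc(OCOC)c(OCOC)c3)(C(=O)OCc3ccc(OC)cc3)C[C@H]2OC(=O)/C=C/c1ccc(OCOC)c(OCOC)c1
F7 | step 16 | 4-methoxybenzyl 3-O-chloroacetyl-1,5-bis-O-[(E)-3,4-bis(methoxymethoxy)cinnamoyl]quinate | O[C@@H]1[C@H](OC(=O)CCl)C[C@@](OC(=O)/C=C/c2ccc(OCOC)c(OCOC)c2)(C(=O)OCc2ccc(OC)cc2)C[C@H]1OC(=O)/C=C/c1ccc(OCOC)c(OCOC)c1
F8 | step 16 | 4-methoxybenzyl 4-O-(4-tert-butoxy-4-oxobutanoyl)-3-O-chloroacetyl-1,5-bis-O-[(E)-3,4-bis(methoxymethoxy)cinnamoyl]quinate | CC(C)(C)OC(=O)CCC(=O)O[C@@H]1[C@H](OC(=O)CCl)C[C@@](OC(=O)/C=C/c2ccc(OCOC)c(OCOC)c2)(C(=O)OCc2ccc(OC)cc2)C[C@H]1OC(=O)/C=C/c1ccc(OCOC)c(OCOC)c1
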